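The three O–Si bonds are cut first. The pendant 4-hydroxy-2-pyranone is then cut at C5'–C6' and O1'–C2', leading back to a carboxyl group on C3 and 2,2,6-trimethyl-1,3-dioxin-4-one.
The central cut is C2–C3 of the dihydrofuran ring (O1, C2, C3, C3a, C7a). C2 bears the catechol ring and is bonded to O1, so in the ring-opened 4-benzyloxy-2-pyranone its C–H bond is benzylic, α to oxygen and five atoms from a carbenoid centre at C3, which allows a 1,5 C–H insertion.
The remaining cuts are C3–C3a (palladium coupling of a 3-iodopyranone with a diazoacetate), O1–C2 (Mitsunobu etherification) and the styryl C=C (vinylogous aldol addition, then elimination).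
Forward, the purchased pyranone ring is iodinated, O-benzylated and extended to the styrylpyranone. The diazo ester is attached, the dihydrofuran ring closes, the second pyranone ring is built last through an acylketene, and fluoride frees the phenols.
C2 comes from the chiral dirhodium carboxylate in the insertion, C3 from base equilibration to trans relative to C2, and the E alkene from a conjugation-controlled E1cB elimination.
The ester is 2,2,2-trichloroethyl because zinc removes it without hydroxide or strong acid. The styryl group is installed before ring closure so that strong base meets the finished stereocentres only in the one acylation step.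

Key step: step 11

Abbreviations: TBS = tert-butyldimethylsilyl, TBSO = tert-butyldimethylsilyloxy, TCE = 2,2,2-trichloroethyl, Ts = 4-toluenesulfonyl, CDI = 1,1'-carbonyldiimidazole, Rh2(R-PTTL)4 = dirhodium tetrakis[N-phthaloyl-(R)-tert-leucinate].

Assumption: the sense of induction is taken from the 2-aryl-2,3-dihydrobenzofuran series, where the (S)-tert-leucinate catalyst favours 2R; the (R)-catalyst is therefore chosen for 2S, and its mirror image replaces it if the pyranone series runs the other way.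

Step 1
Reactants: 1 3,4-dihydroxybenzaldehyde
Product: 2 3,4-bis(TBSO)benzaldehyde
Conditions: TBSCl (2.4 equiv), imidazole (5 equiv), DMF, 0 °C → rt
Reagents that add atoms: tert-butyldimethylsilyl chloride, CC(C)(C)[Si](C)(C)Cl
Why: Silylation of phenols with a silyl chloride and imidazole leaves the aldehyde untouched and gives aryl silyl ethers that later leave with buffered fluoride.

Step 2
Reactants: 2 3,4-bis(TBSO)benzaldehyde
Product: 3 [3,4-bis(TBSO)phenyl]methanol
Conditions: NaBH4 (1 equiv), THF/MeOH, 0 °C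
Reagents that add atoms: none
Why: Borohydride reduction of an aromatic aldehyde is fast at 0 °C and should spare the aryl silyl ethers when kept short and cold.

Step 3
Reactants: 4 4-hydroxy-6-methyl-2H-pyran-2-one
Product: 5 4-hydroxy-3-iodo-6-methyl-2H-pyran-2-one
Conditions: N-iodosuccinimide (1.05 equiv), MeCN, 0 °C → rt, dark
Reagents that add atoms: N-iodosuccinimide, O=C1CCC(=O)N1I
Why: Electrophilic iodination of the enolised 1,3-dicarbonyl unit occurs at C3, the carbon between the two oxygen-bearing carbons, and the iodine later also blocks C-alkylation.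

Step 4
Reactants: 5 4-hydroxy-3-iodo-6-methyl-2H-pyran-2-one; 3 [3,4-bis(TBSO)phenyl]methanol
Product: 6 4-{[3,4-bis(TBSO)phenyl]methoxy}-3-iodo-6-methyl-2H-pyran-2-one
Conditions: PPh3 (1.3 equiv), DIAD (1.3 equiv), THF, 0 °C → rt
Reagents that add atoms: none
Why: Mitsunobu etherification suits the acidic vinylogous-acid 4-OH and a primary benzylic alcohol, normally gives the 4-alkoxy-2-pyranone rather than the 2-alkoxy-4-pyranone, and cannot alkylate the occupied C3.

Step 5
Reactants: 7 4-hydroxybenzaldehyde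
Product: 8 4-(TBSO)benzaldehyde
Conditions: TBSCl (1.2 equiv), imidazole (2.5 equiv), DMF, rt
Reagents that add atoms: tert-butyldimethylsilyl chloride, CC(C)(C)[Si](C)(C)Cl
Why: This is the same phenol silylation as in step 1, so all three phenols can be freed together at the end.

Step 6
Reactants: 6 4-{[3,4-bis(TBSO)phenyl]methoxy}-3-iodo-6-methyl-2H-pyran-2-one; 8 4-(TBSO)benzaldehyde
Product: 10 4-{[3,4-bis(TBSO)phenyl]methoxy}-6-{2-hydroxy-2-[4-(TBSO)phenyl]ethyl}-3-iodo-2H-pyran-2-one (racemic), via lithium dienolate 9 (not isolated)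
Conditions: LiN(SiMe3)2 (1.1 equiv), THF, −78 °C; 8 (1.2 equiv), −78 °C; AcOH quench
Reagents that add atoms: LiN(SiMe3)2, [Li+].C[Si](C)(C)[N-][Si](C)(C)C (its lithium stands in 9 only)
Why: In this vinylogous aldol addition the 6-methyl group is the most acidic C–H (extended dienolate onto the lactone carbonyl), the silylamide does not exchange the C–I bond, and the exocyclic CH2 terminus attacks the non-enolisable aldehyde to give a racemic carbinol centre that the next step removes.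

Step 7
Reactants: 10 4-{[3,4-bis(TBSO)phenyl]methoxy}-6-{2-hydroxy-2-[4-(TBSO)phenyl]ethyl}-3-iodo-2H-pyran-2-one
Product: 12 4-{[3,4-bis(TBSO)phenyl]methoxy}-6-{(E)-2-[4-(TBSO)phenyl]ethenyl}-3-iodo-2H-pyran-2-one, via mesylate 11 (not isolated)
Conditions: MsCl (1.5 equiv), Et3N (3 equiv), dry CH2Cl2, 0 °C; then DBU (2 equiv), 0 °C → rt
Reagents that add atoms: methanesulfonyl chloride, CS(=O)(=O)Cl (its atoms stand in 11 only)
Why: Mesylation followed by E1cB elimination through the same extended dienolate should give the fully conjugated alkene in its thermodynamically favoured E geometry.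

Step 8
Reactants: 13 2,2,2-trichloroethanol; 14 bromoacetyl bromide
Product: 15 TCE bromoacetate
Conditions: NaHCO3 (3 equiv), MeCN, 0 °C
Reagents that add atoms: none
Why: This is O-acylation of an alcohol by an acyl bromide, whose acyl carbon reacts far faster than the alkyl bromide.

Step 9
Reactants: 15 TCE bromoacetate
Product: 16 TCE diazoacetate
Conditions: TsNHNHTs (2 equiv), DBU (5 equiv), THF, 0 °C
Reagents that add atoms: N,N'-ditosylhydrazine, Cc1ccc(cc1)S(=O)(=O)NNS(=O)(=O)c1ccc(C)cc1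
Why: In this diazoacetate synthesis from a bromoacetate, N-alkylation of the bis-sulfonylhydrazine and two base-induced losses of sulfinate leave the diazo group under mild conditions.

Step 10
Reactants: 12 4-{[3,4-bis(TBSO)phenyl]methoxy}-6-{(E)-2-[4-(TBSO)phenyl]ethenyl}-3-iodo-2H-pyran-2-one; 16 TCE diazoacetate
Product: 17 TCE 2-diazo-2-(4-{[3,4-bis(TBSO)phenyl]methoxy}-6-{(E)-2-[4-(TBSO)phenyl]ethenyl}-2-oxo-2H-pyran-3-yl)acetate
Conditions: 16 (1.5 equiv), Pd(PPh3)4 (10 mol %), Ag2CO3 (0.5 equiv), Et3N (1.3 equiv), toluene, rt, dark; product kept cold and used at once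
Reagents that add atoms: none
Why: This palladium-catalysed cross-coupling of aryl or vinyl iodides with diazoacetates retains the diazo group (oxidative addition of zerovalent palladium into C3–I, amine- and silver-assisted palladation of the diazo carbon, reductive elimination at rt) and is known for trichloroethyl diazoacetate.

Step 11
Reactants: 17 TCE 2-diazo-2-(4-{[3,4-bis(TBSO)phenyl]methoxy}-6-{(E)-2-[4-(TBSO)phenyl]ethenyl}-2-oxo-2H-pyran-3-yl)acetate
Product: 19 TCE (2S,3S)-2-[3,4-bis(TBSO)phenyl]-6-{(E)-2-[4-(TBSO)phenyl]ethenyl}-4-oxo-2,3-dihydro-4H-furo[3,2-c]pyran-3-carboxylate (trans), via cis ester 18 (not isolated)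
Conditions: Rh2(R-PTTL)4 (2 mol %), 4 Å MS, toluene (0.02 M, slow addition of 17), −60 → −20 °C; then DBU (0.3 equiv), 0 °C
Reagents that add atoms: none
Why: Rh2(R-PTTL)4 (a dirhodium tetracarboxylate of divalent rhodium) binds the diazo carbon of 17, N2 departs, and the donor–acceptor carbenoid on the future C3 inserts into one of the two enantiotopic OCH2 hydrogens through a concerted but asynchronous three-centre transition state, creating the C2–C3 bond. The closest known reaction type is the enantioselective intramolecular C–H insertion of 2-(benzyloxy)aryl diazoacetates to cis-2-aryl-2,3-dihydrobenzofuran-3-carboxylates under phthaloyl amino acid dirhodium catalysts, of which 17 is the 2-pyranone counterpart. The one ring formed, the dihydrofuran O1–C2–C3–C3a–C7a, closes by 1,5 C–H insertion (carbenoid carbon as atom one, C–H carbon as atom five) and not by substitution or conjugate addition. C2 is set by the chiral pocket of the four phthalimido-tert-leucinate ligands, while C3 arises cis in 18 under kinetic control and is then inverted by catalytic DBU via the ester enolate to the more stable trans ester 19, so C3 takes its configuration from C2. The step needs site selectivity over the styryl alkene, the arenes and the ester CH2: the OCH2 bond is the only C–H within five-ring reach and is activated twice (by O1 and by the silyloxy arene), the trans-disubstituted, pyranone-conjugated alkene cannot be reached within the molecule and is a poor partner for a hindered donor–acceptor carbenoid at high dilution, and the CCl3 group deactivates its neighbouring CH2. Loss of C2 by β-elimination of the pyranolate oxygen during epimerisation would be the reverse of a 5-endo-trig closure, with poor overlap between the C3 enolate and the C2–O1 σ* orbital, and should therefore be slow at 0 °C.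

Step 12
Reactants: 19 TCE (2S,3S)-2-[3,4-bis(TBSO)phenyl]-6-{(E)-2-[4-(TBSO)phenyl]ethenyl}-4-oxo-2,3-dihydro-4H-furo[3,2-c]pyran-3-carboxylate
Product: 20 (2S,3S)-2-[3,4-bis(TBSO)phenyl]-6-{(E)-2-[4-(TBSO)phenyl]ethenyl}-4-oxo-2,3-dihydro-4H-furo[3,2-c]pyran-3-carboxylic acid
Conditions: activated Zn dust (10 equiv), THF/AcOH (3:1), rt
Reagents that add atoms: none
Why: Reductive fragmentation of a trichloroethyl ester by zinc (two-electron reduction, loss of chloride and 1,1-dichloroethene) frees the acid without hydroxide or strong acid, so lactone, silyl ethers, alkene, the C2–O1 bond and both stereocentres should be left alone.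

Step 13
Reactants: 20 (2S,3S)-2-[3,4-bis(TBSO)phenyl]-6-{(E)-2-[4-(TBSO)phenyl]ethenyl}-4-oxo-2,3-dihydro-4H-furo[3,2-c]pyran-3-carboxylic acid; 21 2,2,6-trimethyl-4H-1,3-dioxin-4-one
Product: 24 6-{2-[(2S,3S)-2-[3,4-bis(TBSO)phenyl]-6-{(E)-2-[4-(TBSO)phenyl]ethenyl}-4-oxo-2,3-dihydro-4H-furo[3,2-c]pyran-3-yl]-2-oxoethyl}-2,2-dimethyl-4H-1,3-dioxin-4-one, via acyl imidazolide 22 (not isolated), via dioxinone dienolate 23 (not isolated)
Conditions: 20, CDI (1.1 equiv), THF, rt; cannulated into 21 (3.5 equiv) + LiN(SiMe3)2 (3.4 equiv), THF, −78 °C → −40 °C; AcOH quench at −78 °C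
Reagents that add atoms: 1,1'-carbonyldiimidazole, O=C(n1ccnc1)n1ccnc1 (its imidazolyl group stands in 22 only); LiN(SiMe3)2, [Li+].C[Si](C)(C)[N-][Si](C)(C)C (its lithium stands in 23 only)
Why: This is γ-selective C-acylation of the dioxinone lithium dienolate by an acyl imidazolide (crossed Claisen type), with excess dienolate to absorb the free imidazole and the acidic product, and C3 should stay trans because any enolisation returns to the isomer anti to the C2 aryl group.

Step 14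
Reactants: 24 6-{2-[(2S,3S)-2-[3,4-bis(TBSO)phenyl]-6-{(E)-2-[4-(TBSO)phenyl]ethenyl}-4-oxo-2,3-dihydro-4H-furo[3,2-c]pyran-3-yl]-2-oxoethyl}-2,2-dimethyl-4H-1,3-dioxin-4-one
Product: 26 (2S,3S)-2-[3,4-bis(TBSO)phenyl]-3-(4-hydroxy-2-oxo-2H-pyran-6-yl)-6-{(E)-2-[4-(TBSO)phenyl]ethenyl}-2,3-dihydro-4H-furo[3,2-c]pyran-4-one, via acylketene 25 (not isolated)
Conditions: toluene (0.01 M), 110 °C, 1 h
Reagents that add atoms: none
Why: Thermal retro-[4+2] loss of acetone from the dioxinone gives an acylketene that the enol oxygen of the neighbouring ketone captures, closing the six-membered 4-hydroxy-2-pyranone under neutral conditions.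

Step 15
Reactants: 26 (2S,3S)-2-[3,4-bis(TBSO)phenyl]-3-(4-hydroxy-2-oxo-2H-pyran-6-yl)-6-{(E)-2-[4-(TBSO)phenyl]ethenyl}-2,3-dihydro-4H-furo[3,2-c]pyran-4-one
Product: 27 (2S,3S)-2-(3,4-dihydroxyphenyl)-3-(4-hydroxy-2-oxo-2H-pyran-6-yl)-6-[(E)-2-(4-hydroxyphenyl)ethenyl]-2,3-dihydro-4H-furo[3,2-c]pyran-4-one (CNP0330607.1)
Conditions: n-Bu4NF (3.6 equiv), AcOH (4 equiv), THF, 0 °C, argon; pH 4 buffer work-up
Reagents that add atoms: none
Why: Fluoride desilylation of aryl silyl ethers is driven by the Si–F bond, and the acetic acid buffer keeps the phenols protonated so that neither para-quinone methide opening of C2–O1 nor enolisation at C3 should set in.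

Compound list
1 | 3,4-dihydroxybenzaldehyde | O=Cc1ccc(O)c(O)c1 | starting material
2 | 3,4-bis(TBSO)benzaldehyde | O=Cc1ccc(O[Si](C)(C)C(C)(C)C)c(O[Si](C)(C)C(C)(C)C)c1 | intermediate
3 | [3,4-bis(TBSO)phenyl]methanol | OCc1ccc(O[Si](C)(C)C(C)(C)C)c(O[Si](C)(C)C(C)(C)C)c1 | intermediate
4 | 4-hydroxy-6-methyl-2H-pyran-2-one | Cc1cc(O)cc(=O)o1 | starting material
5 | 4-hydroxy-3-iodo-6-methyl-2H-pyran-2-one | Cc1cc(O)c(I)c(=O)o1 | intermediate
6 | 4-{[3,4-bis(TBSO)phenyl]methoxy}-3-iodo-6-methyl-2H-pyran-2-one | Cc1cc(OCc2ccc(O[Si](C)(C)C(C)(C)C)c(O[Si](C)(C)C(C)(C)C)c2)c(I)c(=O)o1 | intermediate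
7 | 4-hydroxybenzaldehyde | O=Cc1ccc(O)cc1 | starting material
8 | 4-(TBSO)benzaldehyde | O=Cc1ccc(O[Si](C)(C)C(C)(C)C)cc1 | intermediate
9 | lithium dienolate of 6, lithium 4-(arylmethoxy)-3-iodo-6-methylidene-6H-pyran-2-olate (formed in the flask) | [Li+].C=C1C=C(OCc2ccc(O[Si](C)(C)C(C)(C)C)c(O[Si](C)(C)C(C)(C)C)c2)C(I)=C([O-])O1 | intermediate
10 | 4-{[3,4-bis(TBSO)phenyl]methoxy}-6-{2-hydroxy-2-[4-(TBSO)phenyl]ethyl}-3-iodo-2H-pyran-2-one (racemic) | OC(Cc1cc(OCc2ccc(O[Si](C)(C)C(C)(C)C)c(O[Si](C)(C)C(C)(C)C)c2)c(I)c(=O)o1)c1ccc(O[Si](C)(C)C(C)(C)C)cc1 | intermediate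
11 | methanesulfonate of 10 (racemic, formed in the flask) | CS(=O)(=O)OC(Cc1cc(OCc2ccc(O[Si](C)(C)C(C)(C)C)c(O[Si](C)(C)C(C)(C)C)c2)c(I)c(=O)o1)c1ccc(O[Si](C)(C)C(C)(C)C)cc1 | intermediate
12 | 4-{[3,4-bis(TBSO)phenyl]methoxy}-6-{(E)-2-[4-(TBSO)phenyl]ethenyl}-3-iodo-2H-pyran-2-one | O=c1oc(/C=C/c2ccc(O[Si](C)(C)C(C)(C)C)cc2)cc(OCc2ccc(O[Si](C)(C)C(C)(C)C)c(O[Si](C)(C)C(C)(C)C)c2)c1I | intermediate
13 | 2,2,2-trichloroethanol | OCC(Cl)(Cl)Cl | starting material
14 | bromoacetyl bromide | BrCC(=O)Br | starting material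
15 | TCE bromoacetate | BrCC(=O)OCC(Cl)(Cl)Cl | intermediate
16 | TCE diazoacetate | [N-]=[N+]=CC(=O)OCC(Cl)(Cl)Cl | intermediate
17 | TCE 2-diazo-2-(4-{[3,4-bis(TBSO)phenyl]methoxy}-6-{(E)-2-[4-(TBSO)phenyl]ethenyl}-2-oxo-2H-pyran-3-yl)acetate | ClC(Cl)(Cl)COC(=O)C(=[N+]=[N-])c1c(OCc2ccc(O[Si](C)(C)C(C)(C)C)c(O[Si](C)(C)C(C)(C)C)c2)cc(/C=C/c2ccc(O[Si](C)(C)C(C)(C)C)cc2)oc1=O | intermediate
18 | TCE (2S,3R)-2-[3,4-bis(TBSO)phenyl]-6-{(E)-2-[4-(TBSO)phenyl]ethenyl}-4-oxo-2,3-dihydro-4H-furo[3,2-c]pyran-3-carboxylate (cis, formed in the flask) | ClC(Cl)(Cl)COC(=O)[C@@H]1c2c(cc(/C=C/c3ccc(O[Si](C)(C)C(C)(C)C)cc3)oc2=O)O[C@@H]1c1ccc(O[Si](C)(C)C(C)(C)C)c(O[Si](C)(C)C(C)(C)C)c1 | intermediate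
19 | TCE (2S,3S)-2-[3,4-bis(TBSO)phenyl]-6-{(E)-2-[4-(TBSO)phenyl]ethenyl}-4-oxo-2,3-dihydro-4H-furo[3,2-c]pyran-3-carboxylate (trans) | ClC(Cl)(Cl)COC(=O)[C@H]1c2c(cc(/C=C/c3ccc(O[Si](C)(C)C(C)(C)C)cc3)oc2=O)O[C@@H]1c1ccc(O[Si](C)(C)C(C)(C)C)c(O[Si](C)(C)C(C)(C)C)c1 | intermediate
20 | (2S,3S)-2-[3,4-bis(TBSO)phenyl]-6-{(E)-2-[4-(TBSO)phenyl]ethenyl}-4-oxo-2,3-dihydro-4H-furo[3,2-c]pyran-3-carboxylic acid | OC(=O)[C@H]1c2c(cc(/C=C/c3ccc(O[Si](C)(C)C(C)(C)C)cc3)oc2=O)O[C@@H]1c1ccc(O[Si](C)(C)C(C)(C)C)c(O[Si](C)(C)C(C)(C)C)c1 | intermediate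
21 | 2,2,6-trimethyl-4H-1,3-dioxin-4-one | CC1=CC(=O)OC(C)(C)O1 | starting material
22 | N-acylimidazole of 20, (2S,3S) (formed in the flask) | O=C(n1ccnc1)[C@H]1c2c(cc(/C=C/c3ccc(O[Si](C)(C)C(C)(C)C)cc3)oc2=O)O[C@@H]1c1ccc(O[Si](C)(C)C(C)(C)C)c(O[Si](C)(C)C(C)(C)C)c1 | intermediate
23 | lithium dienolate of 21, lithium 2,2-dimethyl-6-methylidene-6H-1,3-dioxin-4-olate (formed in the flask) | [Li+].C=C1C=C([O-])OC(C)(C)O1 | intermediate
24 | 6-{2-[(2S,3S)-2-[3,4-bis(TBSO)phenyl]-6-{(E)-2-[4-(TBSO)phenyl]ethenyl}-4-oxo-2,3-dihydro-4H-furo[3,2-c]pyran-3-yl]-2-oxoethyl}-2,2-dimethyl-4H-1,3-dioxin-4-one | CC1(C)OC(=O)C=C(CC(=O)[C@H]2c3c(cc(/C=C/c4ccc(O[Si](C)(C)C(C)(C)C)cc4)oc3=O)O[C@@H]2c2ccc(O[Si](C)(C)C(C)(C)C)c(O[Si](C)(C)C(C)(C)C)c2)O1 | intermediate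
25 | acylketene, 5-[(2S,3S)-furopyranon-3-yl]-3,5-dioxopent-1-en-1-one (formed in the flask) | O=C=CC(=O)CC(=O)[C@H]1c2c(cc(/C=C/c3ccc(O[Si](C)(C)C(C)(C)C)cc3)oc2=O)O[C@@H]1c1ccc(O[Si](C)(C)C(C)(C)C)c(O[Si](C)(C)C(C)(C)C)c1 | intermediate
26 | (2S,3S)-2-[3,4-bis(TBSO)phenyl]-3-(4-hydroxy-2-oxo-2H-pyran-6-yl)-6-{(E)-2-[4-(TBSO)phenyl]ethenyl}-2,3-dihydro-4H-furo[3,2-c]pyran-4-one | O=c1cc(O)cc([C@H]2c3c(cc(/C=C/c4ccc(O[Si](C)(C)C(C)(C)C)cc4)oc3=O)O[C@@H]2c2ccc(O[Si](C)(C)C(C)(C)C)c(O[Si](C)(C)C(C)(C)C)c2)o1 | intermediate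
27 | (2S,3S)-2-(3,4-dihydroxyphenyl)-3-(4-hydroxy-2-oxo-2H-pyran-6-yl)-6-[(E)-2-(4-hydroxyphenyl)ethenyl]-2,3-dihydro-4H-furo[3,2-c]pyran-4-one | O=c1cc(O)cc([C@H]2c3c(cc(/C=C/c4ccc(O)cc4)oc3=O)O[C@@H]2c2ccc(O)c(O)c2)o1 | target

Total step count: 15.
Longest linear sequence: 11 steps (1 → 2 → 3 → 6 → 10 → 12 → 17 → 19 → 20 → 24 → 26 → 27; steps 1, 2, 4, 6, 7, 10–15).

Steps most likely to fail

Step 11. With so electron-rich an arene the insertion may drift toward hydride transfer followed by ion-pair collapse. The catalyst pocket would then distinguish the two enantiotopic benzylic hydrogens poorly, and the enantiomeric purity at C2 would be low. The fallback sets out from 17 and comes back at 19. It gives up stereocontrol in the ring closure and gains it by separation. 17 is decomposed with achiral Rh2(OAc)4 in CH2Cl2 at rt, which should give 18 together with its mirror image, the (2R,3S)-cis ester F1. DBU then equilibrates the mixture to the racemic trans ester, that is 19 and its mirror image, the (2R,3R)-trans ester F2. Preparative chromatography on a chiral stationary phase (amylose or cellulose carbamate) separates the two and delivers 19.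

Step 10. The C3–I bond is flanked by the lactone carbonyl and the benzyloxy group. Palladation of the diazo carbon and reductive elimination may therefore be slower than loss of N2 at palladium or hydrodeiodination. The product, formally a cyclic vinyl diazo ester, may also slowly electrocyclise on standing. The fallback sets out from 12 and comes back at 17. It makes the diazo group from a ketone instead of carrying it through a coupling. Iodine–magnesium exchange on 12 (iPrMgCl·LiCl, THF, −40 °C) should give the pyranon-3-ylmagnesium chloride F3. This is run at −78 °C into an excess of bis(2,2,2-trichloroethyl) oxalate F4 (from oxalyl chloride, 13 and pyridine in CH2Cl2) to give the α-keto ester F5. Condensation with tosylhydrazine (CH2Cl2, 40 °C) gives the tosylhydrazone F6, and Et3N or DBU in CH2Cl2 at rt expels sulfinate (Bamford–Stevens type) to give 17.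

Step 13. The basic dienolate may take the acidic C3–H of 22 instead of attacking the acyl carbon. The resulting enolate may then expel the pyranolate oxygen, which opens the C2–O1 bond and erases C2. The fallback sets out from 20 and comes back at 26. It replaces the lithium dienolate by a neutral silyl dienol ether. 20 is converted into the acid chloride F7 with 1-chloro-N,N,2-trimethylprop-1-en-1-amine (CH2Cl2, 0 °C, no HCl formed). F7 is treated with 1-methoxy-1,3-bis(trimethylsilyloxy)buta-1,3-diene in CH2Cl2 from −78 °C to rt (Mukaiyama-type γ-acylation), which after aqueous work-up should give the methyl 3,5-dioxopentanoate F8. DBU in toluene at 60 °C closes F8 to 26 by enol lactonisation.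

Further compounds
F1 | step 11 | TCE (2R,3S)-2-[3,4-bis(TBSO)phenyl]-6-{(E)-2-[4-(TBSO)phenyl]ethenyl}-4-oxo-2,3-dihydro-4H-furo[3,2-c]pyran-3-carboxylate (cis, mirror image of 18) | ClC(Cl)(Cl)COC(=O)[C@H]1c2c(cc(/C=C/c3ccc(O[Si](C)(C)C(C)(C)C)cc3)oc2=O)O[C@H]1c1ccc(O[Si](C)(C)C(C)(C)C)c(O[Si](C)(C)C(C)(C)C)c1
F2 | step 11 | TCE (2R,3R)-2-[3,4-bis(TBSO)phenyl]-6-{(E)-2-[4-(TBSO)phenyl]ethenyl}-4-oxo-2,3-dihydro-4H-furo[3,2-c]pyran-3-carboxylate (trans, mirror image of 19) | ClC(Cl)(Cl)COC(=O)[C@@H]1c2c(cc(/C=C/c3ccc(O[Si](C)(C)C(C)(C)C)cc3)oc2=O)O[C@H]1c1ccc(O[Si](C)(C)C(C)(C)C)c(O[Si](C)(C)C(C)(C)C)c1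
F3 | step 10 | (4-{[3,4-bis(TBSO)phenyl]methoxy}-6-{(E)-2-[4-(TBSO)phenyl]ethenyl}-2-oxo-2H-pyran-3-yl)magnesium chloride | Cl[Mg]c1c(OCc2ccc(O[Si](C)(C)C(C)(C)C)c(O[Si](C)(C)C(C)(C)C)c2)cc(/C=C/c2ccc(O[Si](C)(C)C(C)(C)C)cc2)oc1=O
F4 | step 10 | bis(2,2,2-trichloroethyl) oxalate | O=C(OCC(Cl)(Cl)Cl)C(=O)OCC(Cl)(Cl)Cl
F5 | step 10 | TCE 2-(4-{[3,4-bis(TBSO)phenyl]methoxy}-6-{(E)-2-[4-(TBSO)phenyl]ethenyl}-2-oxo-2H-pyran-3-yl)-2-oxoacetate | ClC(Cl)(Cl)COC(=O)C(=O)c1c(OCc2ccc(O[Si](C)(C)C(C)(C)C)c(O[Si](C)(C)C(C)(C)C)c2)cc(/C=C/c2ccc(O[Si](C)(C)C(C)(C)C)cc2)oc1=O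
F6 | step 10 | tosylhydrazone of F5 (C=N geometry not fixed) | ClC(Cl)(Cl)COC(=O)C(=NNS(=O)(=O)c1ccc(C)cc1)c1c(OCc2ccc(O[Si](C)(C)C(C)(C)C)c(O[Si](C)(C)C(C)(C)C)c2)cc(/C=C/c2ccc(O[Si](C)(C)C(C)(C)C)cc2)oc1=O
F7 | step 13 | (2S,3S)-2-[3,4-bis(TBSO)phenyl]-6-{(E)-2-[4-(TBSO)phenyl]ethenyl}-4-oxo-2,3-dihydro-4H-furo[3,2-c]pyran-3-carbonyl chloride | ClC(=O)[C@H]1c2c(cc(/C=C/c3ccc(O[Si](C)(C)C(C)(C)C)cc3)oc2=O)O[C@@H]1c1ccc(O[Si](C)(C)C(C)(C)C)c(O[Si](C)(C)C(C)(C)C)c1
F8 | step 13 | methyl 5-[(2S,3S)-2-[3,4-bis(TBSO)phenyl]-6-{(E)-2-[4-(TBSO)phenyl]ethenyl}-4-oxo-2,3-dihydro-4H-furo[3,2-c]pyran-3-yl]-3,5-dioxopentanoate | COC(=O)CC(=O)CC(=O)[C@H]1c2c(cc(/C=C/c3ccc(O[Si](C)(C)C(C)(C)C)cc3)oc2=O)O[C@@H]1c1ccc(O[Si](C)(C)C(C)(C)C)c(O[Si](C)(C)C(C)(C)C)c1
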